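Ring A is the dibromo ring (C1 CH2, C2 Br, C3 O, C4 O, C5 Br, C6 H); ring B is the tribromo ring (C1 CH2, C2 Br, C3 OH, C4 OH, C5 Br, C6 Br).
Cuts, in retrosynthetic order: the two O–CH3 bonds of a ring A dimethyl ether; the C2–Br, C5–Br and C6–Br bonds of ring B, all three at once; the ring A C1–CH2 bond (arylmagnesium plus aldehyde, carbinol then deoxygenated); the C–I and two C–Br bonds of ring A, back to veratrole.
Enabling feature: every ring B carbon not bound to oxygen or to the CH2 carries bromine, so a bare 4-substituted catechol only has to be brominated to exhaustion. Ring A keeps one C–H (C6) and is therefore carried as the dibrominated dimethyl ether, each methoxy group wedged between two ortho substituents.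
Forward order: veratrole → 3,6-dibromide → iodide (ring A as nucleophile); 3,4-dihydroxybenzaldehyde → diphenylmethylene ketal (ring B as electrophile); union at the central carbon by Grignard addition; Et3SiH/CF3CO2H gives the CH2 and frees the ring B catechol; tribromination; BBr3 demethylation. No ring is built; both benzene rings are bought.
Stereochemistry: the target has no stereocenter; the carbinol carbon formed at the union is racemic and becomes CH2 one step later.

Key step: step 6

Step 1
Reactants: 1 veratrole (1,2-dimethoxybenzene)
Product: 3 1,4-dibromo-2,3-dimethoxybenzene (3,6-dibromoveratrole), via 3,6-dilithioveratrole 2 (not isolated)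
Conditions: n-BuLi (3 equiv), TMEDA (3 equiv), Et2O, 0 °C → rt; then BrCl2C–CCl2Br (3.5 equiv), THF, −78 °C → rt
Reagents that add atoms: 1,2-dibromo-1,1,2,2-tetrachloroethane, ClC(Cl)(Br)C(Cl)(Cl)Br
Why: Double directed ortho-metalation, in which each methoxy group steers n-BuLi/TMEDA to its only free ortho position (C3 and C6), followed by bromine transfer from the polyhaloethane to both C–Li bonds, so only the 3,6-dibromide can form.

Step 2
Reactants: 3 1,4-dibromo-2,3-dimethoxybenzene
Product: 4 1,4-dibromo-5-iodo-2,3-dimethoxybenzene
Conditions: NIS (1.1 equiv), CF3SO3H (1.2 equiv), CH2Cl2, 0 °C → rt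
Reagents that add atoms: N-iodosuccinimide, O=C1CCC(=O)N1I
Why: Electrophilic aromatic iodination with acid-activated NIS, a system strong enough for deactivated arenes; the two free positions of 3 are equivalent by symmetry and each is para to a methoxy group, so only one mono-iodide is possible, and the first iodine slows a second attack.

Step 3
Reactants: 5 3,4-dihydroxybenzaldehyde
Product: 6 2,2-diphenyl-1,3-benzodioxole-5-carbaldehyde
Conditions: Ph2CCl2 (1.3 equiv), Ph2O, 175 °C
Reagents that add atoms: dichlorodiphenylmethane, ClC(Cl)(c1ccccc1)c1ccccc1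
Why: Ketal formation by double substitution of the catechol oxygens at the benzophenone dichloride carbon with loss of HCl, giving a diphenylmethylene ketal that tolerates the organomagnesium step and is later removed by acid.

Step 4
Reactants: 4 1,4-dibromo-5-iodo-2,3-dimethoxybenzene; 6 2,2-diphenyl-1,3-benzodioxole-5-carbaldehyde
Product: 8 (2,5-dibromo-3,4-dimethoxyphenyl)(2,2-diphenyl-1,3-benzodioxol-5-yl)methanol (racemic), via arylmagnesium chloride 7 (not isolated)
Conditions: i-PrMgCl·LiCl (1.05 equiv), THF, −40 °C; then 6, −40 → 0 °C; aq. NH4Cl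
Reagents that add atoms: none
Why: Iodine–magnesium exchange is much faster at C–I than at C–Br at −40 °C, the ortho-bromo arylmagnesium does not eliminate to an aryne at this temperature, and it adds to the aldehyde (Grignard 1,2-addition); the carbinol stereocenter is formed without control as the racemate and is erased in step 5.

Step 5
Reactants: 8 (2,5-dibromo-3,4-dimethoxyphenyl)(2,2-diphenyl-1,3-benzodioxol-5-yl)methanol
Product: 10 4-[(2,5-dibromo-3,4-dimethoxyphenyl)methyl]benzene-1,2-diol, via ketal-protected diarylmethane 9 (not isolated)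
Conditions: Et3SiH (6 equiv), CF3CO2H–CH2Cl2 (1:1), 0 °C → rt
Reagents that add atoms: none
Why: Ionic hydrogenation, in which the acid ionizes the doubly benzylic carbinol to a cation stabilized by the para oxygen of ring B and the silane delivers hydride, while the same medium cleaves the diphenylmethylene ketal by acidolysis with the silane reducing the diphenylmethyl cation to diphenylmethane, leaving the aryl methyl ethers and aryl bromides of ring A untouched.

Step 6
Reactants: 10 4-[(2,5-dibromo-3,4-dimethoxyphenyl)methyl]benzene-1,2-diol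
Product: 11 3,4,6-tribromo-5-[(2,5-dibromo-3,4-dimethoxyphenyl)methyl]benzene-1,2-diol
Conditions: Br2 (3.1 equiv), AcOH–CH2Cl2 (1:1), 0 °C → rt, dark; aq. Na2S2O4 wash
Reagents that add atoms: bromine, BrBr
Why: Electrophilic aromatic substitution: Br2 attacks the free ring B catechol at C6 (para to the C3 hydroxyl) and then at C5 and C2 (each ortho to a hydroxyl) through Wheland intermediates that rearomatize with loss of HBr, so the C2–Br, C5–Br and C6–Br bonds of ring B form in one operation. The closest known reaction is the exhaustive bromination of catechol and of 4-alkylcatechols with Br2 in acetic acid, the laboratory counterpart of haloperoxidase perbromination. No ring closes and no stereocenter is created. Because all three free positions of ring B are filled, no regiochemical choice arises on that ring. The selectivity needed is between the rings: ring B has two free hydroxyl groups, whereas the single C–H of ring A (C6, para to the C3 methoxy) sits on a ring deactivated by two bromines whose methoxy groups are twisted out of conjugation by their ortho neighbours, and no Lewis acid is present. Three equivalents at low temperature in an acidic medium should hold back oxidation to the ortho-quinone, and the Na2S2O4 wash returns any quinone to the catechol.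

Step 7
Reactants: 11 3,4,6-tribromo-5-[(2,5-dibromo-3,4-dimethoxyphenyl)methyl]benzene-1,2-diol
Product: 12 3,4,6-tribromo-5-[(2,5-dibromo-3,4-dihydroxyphenyl)methyl]benzene-1,2-diol
Conditions: BBr3 (6 equiv), CH2Cl2, −78 °C → rt; then H2O, 0 °C
Reagents that add atoms: none
Why: Lewis-acid cleavage of aryl methyl ethers, in which BBr3 binds each methoxy oxygen and bromide removes the methyl group by SN2 attack, the standard last step for polybrominated phenols, which leaves aryl bromides and the diarylmethane intact.

Compound list
1 | veratrole (1,2-dimethoxybenzene) | COc1ccccc1OC | starting material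
2 | 3,6-dilithioveratrole | [Li]c1ccc([Li])c(OC)c1OC | intermediate
3 | 1,4-dibromo-2,3-dimethoxybenzene (3,6-dibromoveratrole) | COc1c(Br)ccc(Br)c1OC | intermediate
4 | 1,4-dibromo-5-iodo-2,3-dimethoxybenzene | COc1c(Br)cc(I)c(Br)c1OC | intermediate
5 | 3,4-dihydroxybenzaldehyde | O=Cc1ccc(O)c(O)c1 | starting material
6 | 2,2-diphenyl-1,3-benzodioxole-5-carbaldehyde | O=Cc1ccc2OC(c3ccccc3)(c3ccccc3)Oc2c1 | intermediate
7 | (2,5-dibromo-3,4-dimethoxyphenyl)magnesium chloride | COc1c(Br)cc([Mg]Cl)c(Br)c1OC | intermediate
8 | (2,5-dibromo-3,4-dimethoxyphenyl)(2,2-diphenyl-1,3-benzodioxol-5-yl)methanol, racemic | COc1c(Br)cc(C(O)c2ccc3OC(c4ccccc4)(c4ccccc4)Oc3c2)c(Br)c1OC | intermediate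
9 | 5-[(2,5-dibromo-3,4-dimethoxyphenyl)methyl]-2,2-diphenyl-1,3-benzodioxole | COc1c(Br)cc(Cc2ccc3OC(c4ccccc4)(c4ccccc4)Oc3c2)c(Br)c1OC | intermediate
10 | 4-[(2,5-dibromo-3,4-dimethoxyphenyl)methyl]benzene-1,2-diol | COc1c(Br)cc(Cc2ccc(O)c(O)c2)c(Br)c1OC | intermediate
11 | 3,4,6-tribromo-5-[(2,5-dibromo-3,4-dimethoxyphenyl)methyl]benzene-1,2-diol | COc1c(Br)cc(Cc2c(Br)c(O)c(O)c(Br)c2Br)c(Br)c1OC | intermediate
12 | 3,4,6-tribromo-5-[(2,5-dibromo-3,4-dihydroxyphenyl)methyl]benzene-1,2-diol | Oc1c(Br)cc(Cc2c(Br)c(O)c(O)c(Br)c2Br)c(Br)c1O | target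

Total steps: 7. Longest linear sequence: 6 (steps 1, 2, 4, 5, 6 and 7 from veratrole); step 3 is a one-step branch.

Steps most likely to fail

Step 6. The unbrominated catechol of 10 may be oxidized by Br2 to the ortho-quinone faster than it is substituted. The quinone can tautomerize to a quinone methide at the diarylmethane carbon and be trapped there. The third substitution next to the CH2 may also stall, so that surplus reagent starts to attack ring A. The fallback sets out from 5 and comes back at 11. It brings one ring B bromine in before the union, so that the late bromination starts from a less oxidizable bromocatechol and needs only two equivalents. One equivalent of Br2 in AcOH should convert 5 into 3-bromo-4,5-dihydroxybenzaldehyde F1 (attack ortho to the 4-hydroxyl, meta to the formyl group). Ketalization with Ph2CCl2 as in step 3 should give 7-bromo-2,2-diphenyl-1,3-benzodioxole-5-carbaldehyde F2. Addition of arylmagnesium chloride 7 as in step 4 should give racemic (7-bromo-2,2-diphenyl-1,3-benzodioxol-5-yl)(2,5-dibromo-3,4-dimethoxyphenyl)methanol F3. Et3SiH/CF3CO2H as in step 5 should pass through 7-bromo-5-[(2,5-dibromo-3,4-dimethoxyphenyl)methyl]-2,2-diphenyl-1,3-benzodioxole F4 to 3-bromo-5-[(2,5-dibromo-3,4-dimethoxyphenyl)methyl]benzene-1,2-diol F5. Two equivalents of Br2 in AcOH should then fill C2 and C6 of ring B and give 11.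

Step 2. The doubly brominated ring may react too slowly with the iodine electrophile, the strong acid may cause ether cleavage or halogen scrambling, or a second iodine may enter. The fallback sets out from 3 and comes back at 8, replacing electrophilic substitution by deprotonation. LiN(i-Pr)2 in THF at −78 °C should remove one of the two equivalent ring protons ortho to bromine and give (2,5-dibromo-3,4-dimethoxyphenyl)lithium F6. Trapping in the cold with aldehyde 6 should give carbinol 8 directly, bypassing 4 and 7. A short metalation time at −78 °C is meant to limit bromine migration and aryne formation.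

Step 5. The diphenylmethyl cation released from the ketal, or the diarylmethyl cation itself, may alkylate the freed electron-rich catechol ring before the silane reduces it, or ketal cleavage may stay incomplete. The fallback sets out from 5 and comes back at 10. It uses silyl ethers that are removed by fluoride, so no carbocation is present when the catechol is released. t-BuMe2SiCl and imidazole in DMF should convert 5 into 3,4-bis(tert-butyldimethylsilyloxy)benzaldehyde F7. Addition of 7 as in step 4 should give racemic [3,4-bis(tert-butyldimethylsilyloxy)phenyl](2,5-dibromo-3,4-dimethoxyphenyl)methanol F8. A brief Et3SiH/CF3CO2H reduction in CH2Cl2 at −20 °C should give 1,2-bis(tert-butyldimethylsilyloxy)-4-[(2,5-dibromo-3,4-dimethoxyphenyl)methyl]benzene F9. Bu4NF buffered with AcOH in THF at 0 °C should then give 10.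

Further compounds
F1 | step 6 | 3-bromo-4,5-dihydroxybenzaldehyde | O=Cc1cc(O)c(O)c(Br)c1
F2 | step 6 | 7-bromo-2,2-diphenyl-1,3-benzodioxole-5-carbaldehyde | O=Cc1cc(Br)c2OC(c3ccccc3)(c3ccccc3)Oc2c1
F3 | step 6 | (7-bromo-2,2-diphenyl-1,3-benzodioxol-5-yl)(2,5-dibromo-3,4-dimethoxyphenyl)methanol, racemic | COc1c(Br)cc(C(O)c2cc(Br)c3OC(c4ccccc4)(c4ccccc4)Oc3c2)c(Br)c1OC
F4 | step 6 | 7-bromo-5-[(2,5-dibromo-3,4-dimethoxyphenyl)methyl]-2,2-diphenyl-1,3-benzodioxole | COc1c(Br)cc(Cc2cc(Br)c3OC(c4ccccc4)(c4ccccc4)Oc3c2)c(Br)c1OC
F5 | step 6 | 3-bromo-5-[(2,5-dibromo-3,4-dimethoxyphenyl)methyl]benzene-1,2-diol | COc1c(Br)cc(Cc2cc(O)c(O)c(Br)c2)c(Br)c1OC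
F6 | step 2 | (2,5-dibromo-3,4-dimethoxyphenyl)lithium | [Li]c1cc(Br)c(OC)c(OC)c1Br
F7 | step 5 | 3,4-bis(tert-butyldimethylsilyloxy)benzaldehyde | O=Cc1ccc(O[Si](C)(C)C(C)(C)C)c(O[Si](C)(C)C(C)(C)C)c1
F8 | step 5 | [3,4-bis(tert-butyldimethylsilyloxy)phenyl](2,5-dibromo-3,4-dimethoxyphenyl)methanol, racemic | COc1c(Br)cc(C(O)c2ccc(O[Si](C)(C)C(C)(C)C)c(O[Si](C)(C)C(C)(C)C)c2)c(Br)c1OC
F9 | step 5 | 1,2-bis(tert-butyldimethylsilyloxy)-4-[(2,5-dibromo-3,4-dimethoxyphenyl)methyl]benzene | COc1c(Br)cc(Cc2ccc(O[Si](C)(C)C(C)(C)C)c(O[Si](C)(C)C(C)(C)C)c2)c(Br)c1OC
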